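Numbering: ring A is C1 (OH), C2 (Br), C3 (H), C4 (ether O), C5 (Br), C6 (Br). Ring B is C1' (ether O), C2' (OH), C3' (Br), C4' (Br), C5' (OH), C6' (Br).
Enabling feature: in ring A the ether oxygen (C4) and a bromine (C5) sit on adjacent carbons, and the next carbon (C6) bears another bromine. This is the pattern left by nucleophile/electrophile addition across a C4–C5 aryne polarised by C6–Br.
Cuts: the three O–H bonds go back to O–CH3. C4–O and C5–Br are then cut in one operation, giving a ring A silyl triflate, the ring B phenol and a bromine donor.
Forward: no ring is built. Ring A starts from 2,6-dibromoanisole, which already carries C2–Br and C6–Br, and reaches the silyl triflate in four steps. Ring B (2,5-dimethoxyphenol) is perbrominated in one step, the halves are joined in step 6, and step 7 frees the phenols.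
Stereochemistry: the target has no stereocentre. Only regiochemistry matters, and it rests on the mirror symmetry of the ring A intermediates and on the C6 bromine in the aryne step.

Key step: step 6

Assumption: ring A carries its C2 bromine through the aryne step as a spectator. Bromination after the coupling would have to occur ortho to a methoxy group that already has one ortho bromine, and it would compete with C3. The weak inductive bias of C2–Br toward C5 attack is taken to be overridden by C6–Br and the C1 methoxy group.

Step 1
Reactants: 1 2,6-dibromoanisole (1,3-dibromo-2-methoxybenzene)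
Product: 3 3,5-dibromo-4-methoxyphenol, via arylboronic pinacol ester 2 (not isolated)
Conditions: HBpin, [Ir(OMe)(cod)]2 (cat.), 4,4'-di-tert-butyl-2,2'-bipyridine (cat.), THF, 60 °C; evaporate; KHSO5 (as the triple salt 2KHSO5·KHSO4·K2SO4), acetone/H2O, rt
Reagents that add atoms: pinacolborane, CC1(C)OBOC1(C)C (boryl group of 2); potassium peroxymonosulfate, [K+].[O-]S(=O)(=O)OO (phenol oxygen of 3)
Why: Iridium-catalysed C–H borylation is sterically governed and in this 1,2,3-trisubstituted arene reaches only the C–H para to the methoxy group, the C–Br bonds are inert to the catalyst, and peroxymonosulfate then turns C–B into C–OH at the same carbon (one-pot borylation–oxidation route to phenols).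

Step 2
Reactants: 3 3,5-dibromo-4-methoxyphenol
Product: 4 3,5-dibromo-4-methoxyphenyl N-isopropylcarbamate
Conditions: iPrNCO, Et3N (cat.), CH2Cl2, rt
Reagents that add atoms: isopropyl isocyanate, CC(C)N=C=O
Why: Base-catalysed addition of a phenol to an isocyanate (carbamoylation) proceeds without a by-product and installs an ortho-directing group that can later be removed under mild E1cB conditions.

Step 3
Reactants: 4 3,5-dibromo-4-methoxyphenyl N-isopropylcarbamate
Product: 8 3,5-dibromo-4-methoxy-2-(trimethylsilyl)phenyl N-isopropylcarbamate, via N-silyl carbamate 5 (not isolated), via aryllithium 6 (not isolated), via doubly silylated carbamate 7 (not isolated)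
Conditions: TBSOTf (1.05 equiv), TMEDA, Et2O, 0 °C → rt; Me3SiCl, then LiN(iPr)2 (2.1 equiv, THF solution, slow addition), −78 °C; aq NaHSO4
Reagents that add atoms: chlorotrimethylsilane, C[Si](C)(C)Cl; tert-butyldimethylsilyl trifluoromethanesulfonate, CC(C)(C)[Si](C)(C)OS(=O)(=O)C(F)(F)F (silyl group of 5 to 7 only); lithium diisopropylamide, [Li+].CC(C)[N-]C(C)C (lithium of 6 only)
Why: In this directed ortho-metalation with in situ silyl trapping, N-silylation makes the carbamate a tertiary-type director, the amide base (which cannot exchange bromine for lithium) removes one of the two symmetry-equivalent protons flanked by carbamate oxygen and bromine, and Me3SiCl already present captures 6 before it can lose LiBr or shuffle bromine.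

Step 4
Reactants: 8 3,5-dibromo-4-methoxy-2-(trimethylsilyl)phenyl N-isopropylcarbamate
Product: 10 3,5-dibromo-4-methoxy-2-(trimethylsilyl)phenyl trifluoromethanesulfonate, via silylphenol 9 (not isolated)
Conditions: Et2NH, DBU, MeCN, 40 °C; then PhNTf2, rt
Reagents that add atoms: N-phenylbis(trifluoromethanesulfonimide), O=S(=O)(N(c1ccccc1)S(=O)(=O)C(F)(F)F)C(F)(F)F
Why: DBU deprotonates the N–H carbamate, which expels the phenoxide by E1cB loss of isopropyl isocyanate (scavenged by Et2NH), and PhNTf2 sulfonylates the phenoxide in the same flask, a one-pot carbamate cleavage–triflation that spares C–Si and C–Br bonds.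

Step 5
Reactants: 11 2,5-dimethoxyphenol
Product: 12 3,4,6-tribromo-2,5-dimethoxyphenol
Conditions: Br2 (3.5 equiv), AcOH, rt → 60 °C; aq NaHSO3
Reagents that add atoms: bromine, BrBr
Why: Electrophilic aromatic bromination of a ring with three oxygen donors fills all three free positions so that no regiochemical choice arises, C4' and C6' (para and ortho to OH) reacting at once and C3' (ortho to the C2' methoxy group) under the excess reagent and warming.

Step 6
Reactants: 10 3,5-dibromo-4-methoxy-2-(trimethylsilyl)phenyl trifluoromethanesulfonate; 12 3,4,6-tribromo-2,5-dimethoxyphenol; 13 1,2-dibromotetrachloroethane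
Product: 17 2,3,5-tribromo-4-methoxyphenyl 3,4,6-tribromo-2,5-dimethoxyphenyl ether, via potassium phenoxide 14 (not isolated), via aryne 15 (not isolated), via aryl anion 16 (not isolated)
Conditions: 12, KH (1.0 equiv), THF, 0 °C; then 18-crown-6, CsF (3 equiv), 13 (4 equiv); 10 added slowly, THF, 0 °C → rt
Reagents that add atoms: 1,2-dibromotetrachloroethane 13, ClC(Cl)(Br)C(Cl)(Cl)Br (C5 bromine); potassium hydride, [KH] (potassium of 14 and 16 only)
Why: Proposed new method: fluoride attacks the silicon of 10 and triflate departs from C4 to give aryne 15 with its strained bond between C4 and C5, phenoxide 14 adds to it, and aryl anion 16 takes bromine from 13 by halophilic substitution while the donor fragments irreversibly into C2Cl4 and bromide. The closest known reaction types are the fluoride-induced O-arylation of phenols with silylaryl triflates, the distal addition of O and N nucleophiles to 3-haloarynes, and the amino- and thio-halogenation of arynes in which a halogen donor quenches the aryl anion; the pairing of an aryloxide with a bromine donor is what is new. No ring is closed and no stereocentre is formed. The selectivity needed is attack of oxygen at C4 rather than C5: the C6 bromine distorts the aryne so that C4 is the more electrophilic terminus, places the developing charge on C5 next to the C–Br dipole and shields C5 from the doubly ortho-substituted phenoxide, the C1 methoxy group acts in the same sense, and the remote C2 bromine opposes it only weakly. The second requirement is that 16 is brominated faster than it is protonated or expels the C6 bromide, which is why the phenol is deprotonated beforehand with KH, the solvent is THF and not acetonitrile, 13 is in excess and 10 is fed in slowly. Ring B has no free position and its phenoxide is a hard, poorly halophilic base, so it should leave 13 untouched.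

Step 7
Reactants: 17 2,3,5-tribromo-4-methoxyphenyl 3,4,6-tribromo-2,5-dimethoxyphenyl ether
Product: 19 2,3,5-tribromo-6-(2,3,5-tribromo-4-hydroxyphenoxy)benzene-1,4-diol (CNP0277646.0), via tris(dibromoboryl) ether 18 (not isolated)
Conditions: BBr3 (6 equiv), CH2Cl2, −78 °C → rt; H2O, aq Na2S2O4 wash
Reagents that add atoms: boron tribromide, BrB(Br)Br (boron and bromine of 18 only)
Why: BBr3 cleavage of aryl methyl ethers (coordination to oxygen, then SN2 attack of bromide on methyl) is fastest for methoxy groups twisted out of plane by two ortho substituents, as all three are here, it leaves the diaryl ether and the C–Br bonds alone, and the dithionite wash keeps ring B at the hydroquinone level.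

Compound list
1 | 2,6-dibromoanisole | COc1c(Br)cccc1Br | starting material
2 | 2-(3,5-dibromo-4-methoxyphenyl)-4,4,5,5-tetramethyl-1,3,2-dioxaborolane | COc1c(Br)cc(cc1Br)B1OC(C)(C)C(C)(C)O1 | intermediate
3 | 3,5-dibromo-4-methoxyphenol | COc1c(Br)cc(O)cc1Br | intermediate
4 | 3,5-dibromo-4-methoxyphenyl N-isopropylcarbamate | COc1c(Br)cc(OC(=O)NC(C)C)cc1Br | intermediate
5 | 3,5-dibromo-4-methoxyphenyl N-(tert-butyldimethylsilyl)-N-isopropylcarbamate | COc1c(Br)cc(OC(=O)N(C(C)C)[Si](C)(C)C(C)(C)C)cc1Br | intermediate
6 | 2-lithio derivative of 5 (lithium between carbamate oxygen and bromine) | COc1c(Br)cc(OC(=O)N(C(C)C)[Si](C)(C)C(C)(C)C)c([Li])c1Br | intermediate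
7 | 3,5-dibromo-4-methoxy-2-(trimethylsilyl)phenyl N-(tert-butyldimethylsilyl)-N-isopropylcarbamate | COc1c(Br)cc(OC(=O)N(C(C)C)[Si](C)(C)C(C)(C)C)c([Si](C)(C)C)c1Br | intermediate
8 | 3,5-dibromo-4-methoxy-2-(trimethylsilyl)phenyl N-isopropylcarbamate | COc1c(Br)cc(OC(=O)NC(C)C)c([Si](C)(C)C)c1Br | intermediate
9 | 3,5-dibromo-4-methoxy-2-(trimethylsilyl)phenol | COc1c(Br)cc(O)c([Si](C)(C)C)c1Br | intermediate
10 | 3,5-dibromo-4-methoxy-2-(trimethylsilyl)phenyl trifluoromethanesulfonate | COc1c(Br)cc(OS(=O)(=O)C(F)(F)F)c([Si](C)(C)C)c1Br | intermediate
11 | 2,5-dimethoxyphenol | COc1ccc(OC)c(O)c1 | starting material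
12 | 3,4,6-tribromo-2,5-dimethoxyphenol | COc1c(O)c(Br)c(OC)c(Br)c1Br | intermediate
13 | 1,2-dibromotetrachloroethane | ClC(Cl)(Br)C(Cl)(Cl)Br | starting material
14 | potassium 3,4,6-tribromo-2,5-dimethoxyphenoxide | COc1c([O-])c(Br)c(OC)c(Br)c1Br.[K+] | intermediate
15 | 3,5-dibromo-4-methoxybenzyne (ring A with the formal triple bond between C4 and C5) | COC1=C(Br)C#CC=C1Br | intermediate
16 | potassium salt of the C5 aryl anion (17 with a carbanion in place of the C5 bromine) | COc1c(Br)cc(Oc2c(OC)c(Br)c(Br)c(OC)c2Br)[c-]c1Br.[K+] | intermediate
17 | 2,3,5-tribromo-4-methoxyphenyl 3,4,6-tribromo-2,5-dimethoxyphenyl ether | COc1c(Br)cc(Oc2c(OC)c(Br)c(Br)c(OC)c2Br)c(Br)c1Br | intermediate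
18 | tris(O-dibromoboryl) derivative of 19 | BrB(Br)Oc1c(Br)cc(Oc2c(OB(Br)Br)c(Br)c(Br)c(OB(Br)Br)c2Br)c(Br)c1Br | intermediate
19 | 2,3,5-tribromo-6-(2,3,5-tribromo-4-hydroxyphenoxy)benzene-1,4-diol | Oc1c(Br)cc(Oc2c(O)c(Br)c(Br)c(O)c2Br)c(Br)c1Br | target

Total step count: 7. Longest linear sequence: 6 (steps 1, 2, 3, 4, 6, 7).

Steps most likely to fail

**Step 6.**
- The aryl anion may pick up a proton or expel the C6 bromide before bromine transfer.
- The bromide that accumulates may add to the aryne in competition with the hindered phenoxide.
- The donor may intercept the fluoride-activated C5–Si bond before triflate leaves.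
- The phenoxide may attack the sulfur of the triflate.

The fallback sets out from 10 and 12 and returns at 17, making the two bonds one after the other by known reactions. With free phenol 12 and CsF in MeCN at rt (fluoride-induced O-arylation of phenols with silylaryl triflates), the aryl anion takes the phenol proton. This gives 3,5-dibromo-4-methoxyphenyl 3,4,6-tribromo-2,5-dimethoxyphenyl ether F1, whose ring A is symmetric. Its only two ring protons are equivalent and each lies between the ether oxygen and a bromine. Directed magnesiation with (tmp)MgCl·LiCl (tmp = 2,2,6,6-tetramethylpiperidide) in THF at −25 °C should therefore give the C5 arylmagnesium chloride F2. F2 holds its neighbouring bromine at this temperature, and quenching with 13 gives 17.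

**Step 3.**
- Bromine may migrate between aryllithium and unreacted aryl bromide.
- LiBr may be lost to give an aryne.
- A second silylation may occur at the equivalent proton on the other side of the carbamate if base is in excess.

The fallback sets out from 3 and returns at 10. It replaces deprotonation by halogen–metal exchange and bypasses steps 2 to 4. N-Iodosuccinimide (1 equiv) with catalytic TsOH in MeCN iodinates one of the two equivalent positions ortho to OH and gives 3,5-dibromo-2-iodo-4-methoxyphenol F3. Warm (Me3Si)2NH converts it into the trimethylsilyl ether F4. n-BuLi in THF at −78 °C exchanges iodine selectively over bromine. The resulting 2-lithioaryl silyl ether F5 passes by retro-Brook O-to-C silyl shift into lithium 3,5-dibromo-4-methoxy-2-(trimethylsilyl)phenoxide F6, which Tf2O converts into 10 in the same flask.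

**Step 5.**
- Bromination may stall after two substitutions, because C3' is activated by a single methoxy group.
- Forcing conditions may bring oxidative loss of methyl groups.

The fallback sets out from 11 and returns at 19. It postpones the reluctant bromination until its neighbour is a free hydroxy group. Br2 (2 equiv) in CH2Cl2 at 0 °C gives 4,6-dibromo-2,5-dimethoxyphenol F7, which takes the place of 12 under the conditions of step 6. This gives 2,3,5-tribromo-4-methoxyphenyl 4,6-dibromo-2,5-dimethoxyphenyl ether F8. BBr3 as in step 7 gives 2,6-dibromo-3-(2,3,5-tribromo-4-hydroxyphenoxy)benzene-1,4-diol F9. Br2 (1 equiv) in AcOH at rt with an aq Na2S2O4 wash then brominates C3'. That position is now ortho to a hydroquinone hydroxy group (classical nuclear bromination of hydroquinones), while the last ring A proton is meta to its hydroxy group and should stay untouched.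

Further compounds
F1 | step 6 | 3,5-dibromo-4-methoxyphenyl 3,4,6-tribromo-2,5-dimethoxyphenyl ether | COc1c(Br)cc(Oc2c(OC)c(Br)c(Br)c(OC)c2Br)cc1Br
F2 | step 6 | C5 arylmagnesium chloride derived from F1 | COc1c(Br)cc(Oc2c(OC)c(Br)c(Br)c(OC)c2Br)c([Mg]Cl)c1Br
F3 | step 3 | 3,5-dibromo-2-iodo-4-methoxyphenol | COc1c(Br)cc(O)c(I)c1Br
F4 | step 3 | (3,5-dibromo-2-iodo-4-methoxyphenoxy)trimethylsilane | COc1c(Br)cc(O[Si](C)(C)C)c(I)c1Br
F5 | step 3 | (3,5-dibromo-2-lithio-4-methoxyphenoxy)trimethylsilane | COc1c(Br)cc(O[Si](C)(C)C)c([Li])c1Br
F6 | step 3 | lithium 3,5-dibromo-4-methoxy-2-(trimethylsilyl)phenoxide | COc1c(Br)cc([O-])c([Si](C)(C)C)c1Br.[Li+]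
F7 | step 5 | 4,6-dibromo-2,5-dimethoxyphenol | COc1cc(Br)c(OC)c(Br)c1O
F8 | step 5 | 2,3,5-tribromo-4-methoxyphenyl 4,6-dibromo-2,5-dimethoxyphenyl ether | COc1c(Br)cc(Oc2c(OC)cc(Br)c(OC)c2Br)c(Br)c1Br
F9 | step 5 | 2,6-dibromo-3-(2,3,5-tribromo-4-hydroxyphenoxy)benzene-1,4-diol | Oc1c(Br)cc(Oc2c(O)cc(Br)c(O)c2Br)c(Br)c1Br
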